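## Structural features

Garcinisidone E is an achiral depsidone (C28H30O7). Ring A (the acyl ring) and ring B (the phenolic ring) are joined twice: by an aryl ester from the ring A carbonyl to a ring B oxygen, and by a diaryl ether between the neighbouring carbons, so a seven-membered dioxepinone lies between the two benzene rings. Ring A is fully substituted: the carbonyl carbon C1 is flanked by the ether oxygen on C2 and a free hydroxyl on C6, each of these is flanked by a prenyl group (C3, C5), and a free hydroxyl on C4 sits between the prenyl groups. Ring B carries, in order round the ring, the ester oxygen, the ether oxygen, its only hydrogen, a free hydroxyl, and the oxygen and the vinyl carbon of an angularly fused 2,2-dimethyl-2H-pyran; the ester oxygen therefore stands next to the pyran carbon and the ether oxygen next to the CH. There is no stereocentre, so there are no neighbouring stereocentres to relate and every problem is one of regiochemistry. The fragile parts are the three electron-rich double bonds (acid closes a prenyl group onto an ortho phenol; peracids and strong oxidants attack them), the aryl ester of the seven-membered ring (opened by alkoxide or hydroxide) and the oxygen-rich ring B, which is one oxidation level from a quinone. The real difficulty is to place two C-prenyl groups on a phloroglucinol-type ring without O-alkylation, double alkylation at one carbon or chroman formation, to tell the three ring A oxygens apart, and to attach ring B in the right orientation. The key step uses the mirror plane of ring A through C1 and C4: the oxygens on C2 and C6 are equivalent, and each has exactly one free ortho carbon (C3, C5), which is the carbon that must carry a prenyl group.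

## Logic of the disconnections

17 ⇒ 16. The O–Si bond on the ring A oxygen para to the lactone carbonyl is the last bond cleaved in the forward direction. This oxygen is the most acidic and least hindered of ring A before prenylation and has to stay masked from the first step to the last C–O bond formation. Nothing is gained in skeleton, but the three ring A oxygens become distinguishable. The forward unmasking must spare an aryl ester, three alkenes and an oxidizable ring B, which points to buffered fluoride.

16 ⇒ 15. The lactone bond between the carbonyl carbon and the ring B oxygen is cut. Once the diaryl ether holds the rings together, only the ring B hydroxyl next to the ether oxygen can reach the ester, so the regiochemistry of ring closure is automatic. The central ring is opened and a methyl ester with a free hydroxyl remains. The forward step is an acyl transfer from a methyl ester to an aryl oxygen and has to be driven by removal of methanol under a weak base, with air excluded.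

15 ⇒ 14. No bond is cut; ring B is raised to the quinone oxidation level. As a quinone, ring B becomes an electrophile at exactly the carbon that must carry the ether oxygen, and both hydroxyls of 15 are already present as carbonyl groups. The forward reduction must leave the alkenes, the ester and the silyl ether alone.

14 ⇒ 8 + 13. The diaryl ether bond between the ring A oxygen and C6 of the quinone is cut. This divides the molecule into two halves of similar size and makes the route convergent. The site on ring B is fixed by the leaving group of 13, and the two hydroxyls of 8 are equivalent, so only one mono-ether is possible. The forward step needs substitution at the methoxy-bearing carbon only, one arylation only, and a silyl ether that holds under base.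

13 ⇒ 12 ⇒ 9 + 10. First the O–CH3 bond is cut. Then two bonds of the pyran are cut, the ring B carbon to CH bond and the O–C(CH3)2 bond. The bicyclic quinone is reduced to two commercial compounds. The forward annulation must stop after one pyran has formed on the symmetric 9.

8 ⇒ 6 (through 7). The two aryl–CH2 bonds of the prenyl groups are cut, and each C5 unit is reattached through its tertiary carbon to the neighbouring oxygen. This removes both C-prenyl groups in one operation and leads back to a symmetric trioxygenated benzoate whose para oxygen is masked. The forward step needs both ethers to migrate to C3 and C5 and nowhere else.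

6 ⇒ 5 ⇒ 2 + 3 (through 4). The vinyl groups are traced back to ethynyl groups, and then both O–C(tertiary) bonds are cut. A tertiary allyl ether cannot be made by direct displacement, whereas a tertiary propargyl ether can be made through a copper allenylidene. The forward sequence needs alkylation at both chelated hydroxyls and a hydrogenation that stops at the alkene.

2 ⇒ 1. The O–Si bond is cut. The forward silylation must take the para hydroxyl only, which is the one hydroxyl not hydrogen-bonded to the ester.

## Other disconnections considered

Alternative 1: The cut runs through the pyran of ring B, at the ring B carbon to CH bond and the O–C(CH3)2 bond. In the forward direction the enolic carbon of a dihydroxyquinone condenses with an unsaturated aldehyde and the resulting oxatriene closes by 6π electrocyclization to pyranoquinone A1, which is the same compound as 12.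
- In its favour: one operation forms two bonds and a ring from two cheap compounds, and it places the pyran oxygen, the pyran carbon and the remaining hydroxyl of ring B in the pattern the target needs.
- Against it here: it solves only ring B and gives no answer for prenylating ring A or joining the rings, and it must stop at one annulation on a symmetric substrate.
- Structure: it builds a ring and two bonds where the chosen key step builds two bonds and no ring, so the alternative is the better on ring construction.
- Mechanism: both are pericyclic; the annulation has to break the symmetry of its substrate, whereas the Claisen step benefits from symmetry.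
- Step economy: a plan resting on A1 alone, with direct C-prenylation of ring A, could be shorter by up to three steps, and that is a point for the alternative on paper. It would pay for this with the poor selectivity of phloroglucinol C-alkylation.
- The chosen plan keeps this annulation as step 5, so on ring B the two plans are equal.

Alternative 2: The ester oxygen is excised, which leads back to xanthone A2 (chroman-fused, ring A as diacetate, ring B as triisopropylsilyl ether). In the forward direction CF3CO3H adds to the xanthone carbonyl and the electron-rich ring B aryl migrates to oxygen in a Baeyer–Villiger step, expanding the pyranone to the dioxepinone of A3.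
- In its favour: xanthones such as A2 are reached by classical acylation and cyclodehydration, and one step forms both C–O bonds of the ester and the seven-membered ring. The chosen plan needs arylation, reduction and lactonization for the same ring, so the alternative is the better on this count.
- Against it here: the peracid would epoxidize prenyl and chromene double bonds, so A2 must carry a saturated chroman and no prenyl groups. Both prenyl groups and the chromene unsaturation then have to be introduced on the base-sensitive depsidone A3, which brings back the ring A regiochemistry problem at the worst stage.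
- Mechanism: the direction of migration rests on an electronic bias (acetates against a silyl ether), and the doubly conjugated xanthone carbonyl is a weak electrophile. In the chosen plan the orientation follows from the positions of a leaving group and the nearest hydroxyl.
- Step economy: the extra protecting-group changes, the late prenylation and the dehydrogenation should make it longer overall.

Alternative 3: The diaryl ether is cut and the ring A carbonyl is attached to a ring B carbon, giving benzophenone A4. In the forward direction PhI(OAc)2 oxidizes the ring B phenol ortho to the ketone and a ring A hydroxyl closes on the ketone-bearing carbon to give spiro grisadienedione A5. The spiro carbon is racemic, which is of no consequence because a 1,2-acyl shift from carbon to oxygen then destroys it and gives bis-silyl depsidone A6; desilylation would finish the synthesis.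
- In its favour: the ether bond forms intramolecularly, which avoids a reversible intermolecular substitution by a hindered phenol, and this is a point on which it is better than step 7 of the chosen plan. The route follows the presumed biogenesis, and the symmetry of ring A makes the choice of attacking hydroxyl irrelevant.
- Equal point: ring A of A4 could be made by the same twofold Claisen rearrangement.
- Against it here: A4 is a ketone between two fully ortho-substituted, electron-rich rings, and its assembly from an aryl metal and an aldehyde with later oxidation needs more protecting groups and steps than the ether coupling.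
- Mechanism: hypervalent iodine must oxidize one phenol in the presence of three electron-rich alkenes, and the acyl shift must go to the correct oxygen and not revert to A4.
- Step economy: it is probably no shorter and carries more risk in the fragment union.

Key step: step 4

Remark on the chemistry: the silyl group is taken to be tert-butyldimethylsilyl throughout, and the activated form of 3 is its trifluoroacetate 4, made in the flask.

## Route

Step 1
Reactants: 1 methyl 2,4,6-trihydroxybenzoate
Product: 2 methyl 4-[(tert-butyldimethylsilyl)oxy]-2,6-dihydroxybenzoate
Conditions: TBSCl (1.05 equiv), imidazole, DMF, 0 °C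
Reagents that add atoms: tert-butyldimethylsilyl chloride (TBSCl), CC(C)(C)[Si](C)(C)Cl
Why: Silylation of a phenol; the 4-hydroxyl is the most acidic and the only one not held in a hydrogen bond to the ester, so one equivalent of silyl chloride should react there and leave the two chelated ortho hydroxyls free.

Step 2
Reactants: 2 methyl 4-[(tert-butyldimethylsilyl)oxy]-2,6-dihydroxybenzoate; 3 2-methylbut-3-yn-2-ol
Product: 5 methyl 4-[(tert-butyldimethylsilyl)oxy]-2,6-bis[(2-methylbut-3-yn-2-yl)oxy]benzoate, via 2-methylbut-3-yn-2-yl trifluoroacetate 4 (not isolated)
Conditions: 3 (3 equiv), (CF3CO)2O, DBU, MeCN, −5 °C; then 2, DBU, CuCl2·2H2O (cat.), MeCN, 0 °C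
Reagents that add atoms: none
Why: Copper-catalysed propargylic O-alkylation of phenols; the copper acetylide of 4 ionizes to a copper allenylidene that the DBU phenoxide captures at the tertiary carbon, so both chelated ortho oxygens should give 1,1-dimethylpropargyl ethers without C-alkylation.

Step 3
Reactants: 5 methyl 4-[(tert-butyldimethylsilyl)oxy]-2,6-bis[(2-methylbut-3-yn-2-yl)oxy]benzoate
Product: 6 methyl 4-[(tert-butyldimethylsilyl)oxy]-2,6-bis[(2-methylbut-3-en-2-yl)oxy]benzoate
Conditions: H2 (1 atm), Pd/CaCO3 poisoned with Pb(OAc)2, quinoline, EtOAc, rt
Reagents that add atoms: none
Why: Lindlar semihydrogenation; on the poisoned catalyst the terminal alkynes are reduced much faster than the vinyl groups they give, and the reaction is stopped after two equivalents of hydrogen.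

Step 4
Reactants: 6 methyl 4-[(tert-butyldimethylsilyl)oxy]-2,6-bis[(2-methylbut-3-en-2-yl)oxy]benzoate
Product: 8 methyl 4-[(tert-butyldimethylsilyl)oxy]-2,6-dihydroxy-3,5-bis(3-methylbut-2-enyl)benzoate, via mono-rearranged phenol 7 (not isolated)
Conditions: o-xylene (degassed), 130 °C, base-washed sealed tube
Reagents that add atoms: none
Why: This is a thermal aromatic Claisen rearrangement run twice on one ring. Each aryl 1,1-dimethylallyl ether passes through a chair-like six-membered (3,3) transition state in which the O–C(tertiary) bond breaks while the terminal CH2 of the vinyl group bonds to the free ortho carbon (C3 or C5); the ortho-dienone then enolizes to the phenol, and the allylic transposition leaves a linear 3-methylbut-2-enyl group. The closest known reaction type is the rearrangement of aryl reverse-prenyl ethers to ortho-prenylphenols, which runs at lower temperature than that of simple allyl ethers because the breaking bond is tertiary and the crowded 2,6-dialkoxybenzoate is relieved of strain. No ring closes and no stereocentre forms; the first shift gives 7 and its remaining ether migrates in the same way to give 8. The selectivity needed is positional, since each ether must go to C3 or C5 and must not travel on to the para carbon. The substrate secures this: the other ortho carbon of each ether is C1, which carries the ester, so a shift there gives a dienone that cannot enolize and can only revert, and C4 carries the silyloxy group, so no site is open for a following Cope shift. The new phenols are at once held in hydrogen bonds to the ester, which should damp their addition across the prenyl double bonds, and the silyl ether has no acid or nucleophile to react with under neutral thermal conditions. The product is a mirror-symmetric diphenol with two equivalent free ortho hydroxyls and a masked para oxygen, which is the differentiation the ether-forming step needs.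

Step 5
Reactants: 9 2,5-dihydroxy-1,4-benzoquinone; 10 3-methylbut-2-enal
Product: 12 6-hydroxy-2,2-dimethyl-2H-chromene-5,8-dione, via 1-oxatriene 11 (not isolated)
Conditions: 9 (2 equiv), pyridine, 90 °C, slow addition of 10
Reagents that add atoms: none
Why: Knoevenagel condensation at the enolic carbon of the vinylogous acid gives 11, which closes by oxa-6π electrocyclization to the 2H-pyran; either flanking carbonyl oxygen can act as the terminus because both modes give 12 after tautomerization to the hydroxy-para-quinone. An excess of 9 and slow addition of 10 should hold the reaction at one annulation.

Step 6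
Reactants: 12 6-hydroxy-2,2-dimethyl-2H-chromene-5,8-dione
Product: 13 6-methoxy-2,2-dimethyl-2H-chromene-5,8-dione
Conditions: Me2SO4, K2CO3, acetone, 56 °C
Reagents that add atoms: dimethyl sulfate, COS(=O)(=O)OC
Why: O-alkylation of a vinylogous carboxylic acid; the potassium salt of the hydroxyquinone should be methylated on the oxygen of C6 to give the para-quinone vinylogous ester, and the conditions are free of acid, which the chromene would not tolerate.

Step 7
Reactants: 8 methyl 4-[(tert-butyldimethylsilyl)oxy]-2,6-dihydroxy-3,5-bis(3-methylbut-2-enyl)benzoate; 13 6-methoxy-2,2-dimethyl-2H-chromene-5,8-dione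
Product: 14 methyl 4-[(tert-butyldimethylsilyl)oxy]-2-[(2,2-dimethyl-5,8-dioxo-5,8-dihydro-2H-chromen-6-yl)oxy]-6-hydroxy-3,5-bis(3-methylbut-2-enyl)benzoate
Conditions: 8 (1.1 equiv), Cs2CO3, 4 Å MS, DMF, 0 °C to rt, slow addition of 13
Reagents that add atoms: none
Why: Addition–elimination on an alkoxyquinone (vinylogous transesterification); the phenoxide adds to C6, which is β to the more electrophilic C8 carbonyl and carries the leaving group, and methoxide is expelled, protonated and taken up by the sieves. The two hydroxyls of 8 are equivalent, so only one mono-ether can form, and a slight excess of 8 should suppress a second arylation.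

Step 8
Reactants: 14 methyl 4-[(tert-butyldimethylsilyl)oxy]-2-[(2,2-dimethyl-5,8-dioxo-5,8-dihydro-2H-chromen-6-yl)oxy]-6-hydroxy-3,5-bis(3-methylbut-2-enyl)benzoate
Product: 15 methyl 4-[(tert-butyldimethylsilyl)oxy]-2-[(5,8-dihydroxy-2,2-dimethyl-2H-chromen-6-yl)oxy]-6-hydroxy-3,5-bis(3-methylbut-2-enyl)benzoate
Conditions: Na2S2O4, THF/H2O, rt, argon; extractive work-up under argon, used crude
Reagents that add atoms: none
Why: Dithionite reduction of a quinone to its hydroquinone; the reagent does not touch alkenes, esters or silyl ethers.

Step 9
Reactants: 15 methyl 4-[(tert-butyldimethylsilyl)oxy]-2-[(5,8-dihydroxy-2,2-dimethyl-2H-chromen-6-yl)oxy]-6-hydroxy-3,5-bis(3-methylbut-2-enyl)benzoate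
Product: 16 garcinisidone E tert-butyldimethylsilyl ether (silyl group on the ring A oxygen para to the lactone carbonyl)
Conditions: K2CO3, 4 Å MS, MeCN (degassed), 50 °C
Reagents that add atoms: none
Why: Base-mediated intramolecular transesterification (lactonization, 7-exo-trig); only the C5 oxygen of ring B, ortho to the ether link, can reach the ester, so the ring closes in one orientation. The weak base lets the expelled methoxide be protonated and the sieves remove the methanol, which should pull the equilibrium toward the aryl ester.

Step 10
Reactants: 16 garcinisidone E tert-butyldimethylsilyl ether
Product: 17 garcinisidone E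
Conditions: TBAF, AcOH, THF, 0 °C
Reagents that add atoms: none
Why: Fluoride cleavage of an aryl silyl ether; buffering with acetic acid keeps the medium from becoming basic enough to open the aryl ester, and the alkenes are not affected.

## Compound list

1 | methyl 2,4,6-trihydroxybenzoate | COC(=O)c1c(O)cc(O)cc1O | starting material
2 | methyl 4-[(tert-butyldimethylsilyl)oxy]-2,6-dihydroxybenzoate | COC(=O)c1c(O)cc(O[Si](C)(C)C(C)(C)C)cc1O | intermediate
3 | 2-methylbut-3-yn-2-ol | CC(C)(O)C#C | starting material
4 | 2-methylbut-3-yn-2-yl trifluoroacetate | CC(C)(OC(=O)C(F)(F)F)C#C | intermediate (not isolated)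
5 | methyl 4-[(tert-butyldimethylsilyl)oxy]-2,6-bis[(2-methylbut-3-yn-2-yl)oxy]benzoate | COC(=O)c1c(OC(C)(C)C#C)cc(O[Si](C)(C)C(C)(C)C)cc1OC(C)(C)C#C | intermediate
6 | methyl 4-[(tert-butyldimethylsilyl)oxy]-2,6-bis[(2-methylbut-3-en-2-yl)oxy]benzoate | COC(=O)c1c(OC(C)(C)C=C)cc(O[Si](C)(C)C(C)(C)C)cc1OC(C)(C)C=C | intermediate
7 | methyl 4-[(tert-butyldimethylsilyl)oxy]-2-hydroxy-3-(3-methylbut-2-enyl)-6-[(2-methylbut-3-en-2-yl)oxy]benzoate | COC(=O)c1c(O)c(CC=C(C)C)c(O[Si](C)(C)C(C)(C)C)cc1OC(C)(C)C=C | intermediate (not isolated)
8 | methyl 4-[(tert-butyldimethylsilyl)oxy]-2,6-dihydroxy-3,5-bis(3-methylbut-2-enyl)benzoate | COC(=O)c1c(O)c(CC=C(C)C)c(O[Si](C)(C)C(C)(C)C)c(CC=C(C)C)c1O | intermediate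
9 | 2,5-dihydroxy-1,4-benzoquinone | O=C1C=C(O)C(=O)C=C1O | starting material
10 | 3-methylbut-2-enal | CC(C)=CC=O | starting material
11 | 5-hydroxy-3-(3-methylbut-2-en-1-ylidene)cyclohex-5-ene-1,2,4-trione (1-oxatriene; geometry of the exocyclic double bond not defined) | O=C1C=C(O)C(=O)C(=CC=C(C)C)C1=O | intermediate (not isolated)
12 | 6-hydroxy-2,2-dimethyl-2H-chromene-5,8-dione | O=C1C(O)=CC(=O)C2=C1C=CC(C)(C)O2 | intermediate
13 | 6-methoxy-2,2-dimethyl-2H-chromene-5,8-dione | COC1=CC(=O)C2=C(C=CC(C)(C)O2)C1=O | intermediate
14 | methyl 4-[(tert-butyldimethylsilyl)oxy]-2-[(2,2-dimethyl-5,8-dioxo-5,8-dihydro-2H-chromen-6-yl)oxy]-6-hydroxy-3,5-bis(3-methylbut-2-enyl)benzoate | COC(=O)c1c(O)c(CC=C(C)C)c(O[Si](C)(C)C(C)(C)C)c(CC=C(C)C)c1OC1=CC(=O)C2=C(C=CC(C)(C)O2)C1=O | intermediate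
15 | methyl 4-[(tert-butyldimethylsilyl)oxy]-2-[(5,8-dihydroxy-2,2-dimethyl-2H-chromen-6-yl)oxy]-6-hydroxy-3,5-bis(3-methylbut-2-enyl)benzoate | COC(=O)c1c(O)c(CC=C(C)C)c(O[Si](C)(C)C(C)(C)C)c(CC=C(C)C)c1Oc1cc(O)c2c(c1O)C=CC(C)(C)O2 | intermediate
16 | garcinisidone E tert-butyldimethylsilyl ether (silyl group on the ring A oxygen para to the lactone carbonyl) | CC(C)=CCc1c(O[Si](C)(C)C(C)(C)C)c(CC=C(C)C)c2c(c1O)C(=O)Oc1c(cc(O)c3c1C=CC(C)(C)O3)O2 | intermediate
17 | garcinisidone E | CC(C)=CCc1c(O)c(CC=C(C)C)c2c(c1O)C(=O)Oc1c(cc(O)c3c1C=CC(C)(C)O3)O2 | target

## Step count and least certain steps

Total: 10 steps. Longest linear sequence: 8 steps (steps 1, 2, 3, 4, 7, 8, 9, 10); the ring B branch adds steps 5 and 6.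

Step 4 (key step). The most likely failure is heterolytic loss of the tertiary allyl group in competition with the concerted shift, because the breaking O–C bond is tertiary and traces of acid on the glass promote ionization. A stall after the first migration, or acid-promoted addition of a new phenol across its neighbouring prenyl group, are the other possibilities. Fallback: set out from 1 and C-prenylate both free ring carbons directly (prenyl bromide, DBU, THF, 0 °C) to give methyl 2,4,6-trihydroxy-3,5-bis(3-methylbut-2-enyl)benzoate F1. Then silylate its non-chelated 4-hydroxyl (TBSCl, imidazole, DMF, 0 °C) and rejoin the route at 8. This accepts the lower selectivity of phenoxide C-alkylation in exchange for avoiding the thermal step.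

Step 7. The most likely failure is reversal of the substitution. The aryloxide is a better leaving group than methoxide, so the adduct tends to fall back to 8 and 13, and any methoxide that is not protonated and removed can displace the aryl ether again. The same methoxide could also strip the silyl group. Fallback: set out from 12 and convert the vinylogous acid into its chloride with oxalyl chloride and catalytic DMF in CH2Cl2 at 0 °C, giving 6-chloro-2,2-dimethyl-2H-chromene-5,8-dione F2. Couple F2 with 8 (K2CO3, acetone, 0 °C); chloride does not return, and the route is rejoined at 14.

Step 9. The most likely failure is incomplete acyl transfer, since conversion of a doubly ortho-substituted methyl ester into an aryl ester is uphill unless methanol is removed, together with re-oxidation of the hydroquinone by traces of air. Fallback: set out from 15 and cleave the methyl ester at the methyl carbon (LiI, pyridine, 100 °C, argon, then dilute acid) to give 4-[(tert-butyldimethylsilyl)oxy]-2-[(5,8-dihydroxy-2,2-dimethyl-2H-chromen-6-yl)oxy]-6-hydroxy-3,5-bis(3-methylbut-2-enyl)benzoic acid F3. Close the lactone from the acid with N,N'-dicyclohexylcarbodiimide in CH2Cl2 at 0 °C, the classical depsidone closure, and rejoin the route at 16.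

Step 2. The most likely failure is a stall after the first alkylation, because the second chelated hydroxyl then sits beside a twisted, crowded ester, together with slow desilylation of the electron-poor aryl silyl ether by DBU. Fallback: set out from 2 and form the tertiary allyl ethers directly by Tsuji–Trost O-allylation with tert-butyl 2-methylbut-3-en-2-yl carbonate F4 (from commercial 2-methylbut-3-en-2-ol, n-BuLi and di-tert-butyl dicarbonate). With Pd(PPh3)4 (zerovalent palladium) in THF at 0 °C, the phenoxide should attack the more substituted allyl terminus under kinetic control. This rejoins the route at 6 and bypasses 5 and step 3.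

## Further compounds

F1 | step 4 | methyl 2,4,6-trihydroxy-3,5-bis(3-methylbut-2-enyl)benzoate | COC(=O)c1c(O)c(CC=C(C)C)c(O)c(CC=C(C)C)c1O
F2 | step 7 | 6-chloro-2,2-dimethyl-2H-chromene-5,8-dione | O=C1C(Cl)=CC(=O)C2=C1C=CC(C)(C)O2
F3 | step 9 | 4-[(tert-butyldimethylsilyl)oxy]-2-[(5,8-dihydroxy-2,2-dimethyl-2H-chromen-6-yl)oxy]-6-hydroxy-3,5-bis(3-methylbut-2-enyl)benzoic acid | OC(=O)c1c(O)c(CC=C(C)C)c(O[Si](C)(C)C(C)(C)C)c(CC=C(C)C)c1Oc1cc(O)c2c(c1O)C=CC(C)(C)O2
F4 | step 2 | tert-butyl 2-methylbut-3-en-2-yl carbonate | CC(C)(C)OC(=O)OC(C)(C)C=C
A1 | alternative 1 | 6-hydroxy-2,2-dimethyl-2H-chromene-5,8-dione | O=C1C(O)=CC(=O)C2=C1C=CC(C)(C)O2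
A2 | alternative 2 | chroman-fused xanthone, ring A diacetate, ring B triisopropylsilyl ether | CC(=O)Oc1cc(OC(C)=O)c2c(c1)Oc1cc(O[Si](C(C)C)(C(C)C)C(C)C)c3c(c1C2=O)CCC(C)(C)O3
A3 | alternative 2 | chroman-fused depsidone core, ring A diacetate, ring B triisopropylsilyl ether | CC(=O)Oc1cc(OC(C)=O)c2c(c1)Oc1cc(O[Si](C(C)C)(C(C)C)C(C)C)c3c(c1OC2=O)CCC(C)(C)O3
A4 | alternative 3 | benzophenone: [4-(tert-butyldimethylsilyloxy)-2,6-dihydroxy-3,5-bis(3-methylbut-2-enyl)phenyl] [7-(tert-butyldimethylsilyloxy)-5-hydroxy-2,2-dimethyl-2H-chromen-6-yl] ketone | CC(C)=CCc1c(O[Si](C)(C)C(C)(C)C)c(CC=C(C)C)c(O)c(c1O)C(=O)c1cc(O[Si](C)(C)C(C)(C)C)c2c(c1O)C=CC(C)(C)O2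
A5 | alternative 3 | spiro grisadienedione (racemic spiro carbon) | CC(C)=CCc1c(O[Si](C)(C)C(C)(C)C)c(CC=C(C)C)c2c(c1O)C(=O)C1(O2)C=C(O[Si](C)(C)C(C)(C)C)C3=C(C=CC(C)(C)O3)C1=O
A6 | alternative 3 | garcinisidone E bis(tert-butyldimethylsilyl) ether (ring A para oxygen and ring B hydroxyl silylated) | CC(C)=CCc1c(O[Si](C)(C)C(C)(C)C)c(CC=C(C)C)c2c(c1O)C(=O)Oc1c(cc(O[Si](C)(C)C(C)(C)C)c3c1C=CC(C)(C)O3)O2
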